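## The problem

Numbering used throughout: ring A is C10 (spiro), C1 (CHOAc), C2, C3, C4 (CMe(C19H2OH)), C5 (CH carrying C6H2OAc). The δ-lactone is C10–C20–O–C7(=O)–C8–C9. Ring C is C8, C9, C11, C12, C13, C14 and ring D is C8, C14, C13, C16 (=C17H2), C15 (C=O).

- The target is a 6,7-seco-kaurane: a bicyclo[3.2.1]octane (rings C and D) with a quaternary bridgehead C8, joined to ring A only through the C9–C10 bond, with a δ-lactone that is spiro at C10 and cis-fused to ring C.
- It has seven stereocentres: C8 and C13 (which fix each other), C9, the quaternary C10 and C4, C5 and C1.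
- As written, C10 sits on the face of ring C opposite the C15–C16 bridge (cis to C7), C20 is anti to the C6 arm on C5, the C4 methyl is cis to that arm, and the C1 acetate is cis to C9.
- A C12 carbinol can hand its configuration to C9, C9 together with C5 can control C10, and C10 with C5 can control C1. The C8/C13 pair and the C4/C5 pair are remote from each other, so each needs its own absolute control.
- The α-methylene cyclopentanone is a Michael acceptor, the C6 acetate can migrate to the free C19 hydroxyl under base, and a free C1 hydroxyl can reach the lactone carbonyl. The enone must therefore come last and the final deprotection must not be basic.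
- The enabling feature is that C20 is an OCH2 group on C10, which is α to the oxygenated C1. With C1 as a ketone in a C2=C3 enone, C10 is the only enolisable carbon (C4 is quaternary), and C20 can be the electrophilic carbon of a chloromethyl ester of the C7 acid.

## Retrosynthesis

**Ring D oxidation pattern (39 ⇒ 36 ⇒ 35).** The enone of 39 is traced through PMB ether 38 and allylic alcohol 37 to the exocyclic alkene 36; C15 is the only allylic position that is not a bridgehead. Alkene 36 is cut at C16=C17 to ketone 35. The reason is that ring C and ring A must be hydrogenated on the way, and a 1,1-disubstituted exocyclic alkene cannot be expected to outlast a hindered cis-disubstituted one. Carried as a dioxolane from 12 onward, C16 is inert to hydride, base and hydrogen. The price is three extra steps (7, 9, 27) and a share in step 25.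

**Ring A oxygens (35 ⇒ 33 ⇒ 32 ⇒ 31).** The C1–O bond is made by hydride reduction of ketone 32, and the two acetates are installed only after the silyl ether and the dioxolane are removed together (34). Ketone 32 comes from spiro-lactone 31 by one hydrogenation that saturates both C2=C3 and C11=C12. The forward reduction must deliver hydride anti to C9 and the C6 arm.

**Key cut, C10–C20 (31 ⇒ 29).** Cutting C10–C20 removes the spiro centre and the lactone ring at once and leaves a C1 enone and a C7 chloromethyl ester on C8. Cutting the lactone C–O bond instead would leave the quaternary C10 to be made by an intermolecular reaction at a neopentyl position with no element to choose its face. The forward step asks for regiospecific enolisation, C-alkylation through a six-membered ring, and attack on the face anti to the C6 arm.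

**C9–C10 (29 ⇒ 27 ⇒ 26 ⇒ 15 + 23).** The ester is traced through acid 27 to methyl ester 26, and 26 is cut at C9–C10 by a Claisen transform into exo allylic alcohol 15 and enone ketal 23.
- Alkylation at the secondary neopentyl C9 is not realistic, and an intermolecular conjugate addition to enone 12 would be hindered and would leave a C12 carbonyl to remove.
- The [3,3] shift is intramolecular and moves the exo C12–O bond to an exo C9–C10 bond.
- The enone ketal 23 is used, not the ketal of a saturated ketone, because only C10 can then become the enol ether carbon.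
- The C11=C12 bond left by the shift is kept as a spectator through the key step and removed together with C2=C3 in step 23, so no re-oxidation of ring A is needed.

**Bicyclic alcohol (15 ⇒ 13 ⇒ 12 ⇒ 8 ⇒ 6 ⇒ 5 ⇒ 4 + 2).**
- Hydride reaches C12 of enone 12 from the exo face, so the exo alcohol 15 needs an inversion of endo alcohol 13.
- Enone 12 comes from keto ester 8 by ozonolysis, dehydrogenation and selective ketalisation.
- Ring D of 8 is cut at C13–C16 by a Conia-ene type transform to silyl enol ether 5.
- Adduct 5 is cut at C8–C14 and C9–C11 by a Diels–Alder transform into acrolein 4 and diene 2.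
- Desymmetrising the corresponding 4,4-disubstituted cyclohexanone with a chiral base was set aside, because the two C8 substituents are too similar in size to bias the ring conformation. The cycloaddition sets C8 under catalyst control instead, and the position of the enol ether double bond carries the asymmetry.

**Ring A (23 ⇒ 22 ⇒ 21 ⇒ 19 ⇒ 18 + 2; 18 ⇒ 16 + 17).** Ketal 23 comes from enone 22, made by Saegusa oxidation of the regiodefined enol ether 21. Adduct 19 is cut at C3–C4 and C5–C10 into (E)-enal 18 and the same diene 2. The E geometry gives the C4 methyl cis to the C6 arm, and the same catalyst hand as for 5 serves, because both dienophiles must be attacked on the same face. Enal 18 is a Wittig product of aldehyde 16 and ylide 17.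

## Roads not taken

**Alternative 1: oxidative radical closure of ring D.**
- Cut and key step: C13–C16 is cut last. Mn(OAc)3 with Cu(OAc)2 would oxidise a tert-butyl β-keto ester side chain on C8 of a ring C cyclohexene that already carries the spiro-lactone and ring A. The C16 radical adds to C13, and the C12 radical is oxidised to the C11=C12 alkene, giving β-keto ester A1.
- Merits: the C15 ketone arrives at the right oxidation level, and the C16 ester is a handle for the methylene group. In this respect it is better than the chosen plan, which spends steps on masking C16 and on a late allylic oxidation.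
- Weak points: the step solves none of the hard centres, since C8, C9 and the spiro C10 must all exist before it. On a cyclohexene the 5-exo attack at C13 competes with attack at C12. A1 still has an oxidisable hydrogen between two carbonyls. A C11=C12 bond must still be reduced next to the future enone.
- Comparison: the chosen plan sets against the shorter ring D endgame an early, catalyst-controlled bicycle and a defined answer to C10.

**Alternative 2: anionic oxy-Cope through a temporary ring B.**
- Cut and key step: C9–C10 is cut with C6–C7 still intact. A potassium alkoxide (KH, 18-crown-6), with ring A hidden in a bicyclo[2.2.2]octene and ring C as a cyclohexa-1,4-diene, rearranges, and the enolate is trapped with Me3SiCl as silyl enol ether A2.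
- Merits: one step makes C9–C10 and the quaternary C10 with C20 already attached, with C9 and C10 related by a rigid transition state. This is stronger than the chosen plan, which needs two separate steps (19 and 22) for the same two centres.
- Weak points: the C6–C7 bond must later be cleaved oxidatively, the quaternary C8, ring D and the lactone are all still to be built on a diene, and the carbinol precursor needs a face-selective addition to a hindered ketone. The cis ring fusion that the rearrangement gives must also match the unusual C9/C10 relationship of this target.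
- Comparison: the chosen plan sets against this a bicycle that is complete before the fragments meet and a short path from the key step to the target.

**Alternative 3: silicon-tethered Diels–Alder building ring C on the spiro-lactone.**
- Cut and key step: C8–C14 and C9–C11 are cut. A 3-acetyl-5,6-dihydropyran-2-one spiro-fused to ring A reacts with a butadienylsilyl ether on the C6 oxygen to give siloxane A3.
- Merits: the spiro centre is settled early by simple chemistry, the tether fixes regiochemistry and the face at C9 relative to C10, and C8 becomes quaternary in the cycloaddition. On lactone timing it is at least as good as the chosen plan.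
- Weak points: the dienophile carbon C9 is neopentyl to the spiro centre, the tether closes a seven-membered ring, and the C11–Si bond must be removed without moving the ring C alkene. Ring D still has to be made from the acetyl group, with C13–C16 formation and the whole oxidation pattern to follow.
- Comparison: the chosen plan sets against the early lactone a ring D that is in place from step 4 and a late lactone closure that itself sets C10.

Key step: step 22

Remark on the chemistry: the facial sense of the oxazaborolidinium-catalysed cycloadditions (steps 3 and 14) is assumed to follow the formyl C–H···O binding model with the (R)-catalyst; both dienophiles need attack on the same face, so the (S)-catalyst would be used in both steps if the sense proved opposite.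

Remark on the chemistry: compounds 1, 3, 16, 17 and 28 are taken as commercial; 26, 27 and 29 are drawn as the C10 epimer with C9 trans to the C6 arm, and the other epimer would serve equally because step 22 erases C10.

Abbreviations: TBS = tert-butyldimethylsilyl, TIPS = triisopropylsilyl, PMB = 4-methoxybenzyl.

## Steps

Step 1
Reactants: 1 but-3-en-2-one
Product: 2 2-(triisopropylsilyloxy)buta-1,3-diene
Conditions: iPr3SiOTf, Et3N, Et2O, 0 °C to rt
Reagents that add atoms: triisopropylsilyl trifluoromethanesulfonate, CC(C)[Si](C(C)C)(C(C)C)OS(=O)(=O)C(F)(F)F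
Why: Soft enolisation and O-silylation of the enone gives the 2-silyloxydiene; no stereocentre is formed.

Step 2
Reactants: 3 pent-4-ynal
Product: 4 2-methylidenepent-4-ynal
Conditions: aq. CH2O, pyrrolidine (10 mol%), EtCO2H (10 mol%), iPrOH, 45 °C
Reagents that add atoms: formaldehyde, C=O
Why: Amine-catalysed Mannich condensation and elimination (α-methylenation of an aldehyde); the new carbon becomes C9.

Step 3
Reactants: 4 2-methylidenepent-4-ynal; 2 2-(triisopropylsilyloxy)buta-1,3-diene
Product: 5 (R)-1-(prop-2-ynyl)-4-(triisopropylsilyloxy)cyclohex-3-ene-1-carbaldehyde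
Conditions: (R)-3,3-diphenyl-1-(2-methylphenyl)tetrahydro-1H,3H-pyrrolo[1,2-c][1,3,2]oxazaborole·HN(SO2CF3)2 (20 mol%), CH2Cl2, −78 to −40 °C
Reagents that add atoms: none
Why: Enantioselective Diels–Alder reaction with a cationic oxazaborolidine catalyst, for which 2-substituted acroleins are the standard dienophiles; the catalyst shields one face of the bound enal and so sets C8. The para orientation places the enol ether at C12=C13, which is what makes the ring chiral and prepares step 4.

Step 4
Reactants: 5 (R)-1-(prop-2-ynyl)-4-(triisopropylsilyloxy)cyclohex-3-ene-1-carbaldehyde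
Product: 6 6-methylidene-4-oxobicyclo[3.2.1]octane-1-carbaldehyde (C8 formyl, C12 ketone, C16 exocyclic methylene)
Conditions: Ph3PAuCl (5 mol%), AgBF4 (5 mol%), toluene/MeOH 10:1, rt
Reagents that add atoms: none
Why: Conia-ene type 5-exo-dig carbocyclisation of a silyl enol ether onto an alkyne activated by monovalent gold; C13 attacks the internal alkyne carbon. The one-atom C14 link to C8 forces the new bond cis to the propargyl arm, so C8 dictates C13.

Step 5
Reactants: 6 6-methylidene-4-oxobicyclo[3.2.1]octane-1-carbaldehyde
Product: 7 6-methylidene-4-oxobicyclo[3.2.1]octane-1-carboxylic acid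
Conditions: NaClO2, NaH2PO4, 2-methylbut-2-ene, tBuOH/H2O, 0 °C to rt
Reagents that add atoms: sodium chlorite, [Na+].[O-]Cl=O
Why: Pinnick oxidation of a non-enolisable aldehyde; the scavenger protects the exocyclic alkene from hypochlorite.

Step 6
Reactants: 7 6-methylidene-4-oxobicyclo[3.2.1]octane-1-carboxylic acid
Product: 8 methyl 6-methylidene-4-oxobicyclo[3.2.1]octane-1-carboxylate
Conditions: MeI, K2CO3, DMF, rt
Reagents that add atoms: iodomethane, CI
Why: O-Alkylation of the carboxylate; the bridgehead position of the acid does not matter because the reaction takes place at the methyl carbon.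

Step 7
Reactants: 8 methyl 6-methylidene-4-oxobicyclo[3.2.1]octane-1-carboxylate
Product: 10 methyl 4,6-dioxobicyclo[3.2.1]octane-1-carboxylate, via secondary ozonide 9 (not isolated)
Conditions: O3, CH2Cl2, −78 °C; then Me2S, −78 °C to rt
Reagents that add atoms: ozone, [O-][O+]=O
Why: Ozonolysis of the only alkene turns C16 into a ketone, the form in which it is masked until step 27.

Step 8
Reactants: 10 methyl 4,6-dioxobicyclo[3.2.1]octane-1-carboxylate
Product: 11 methyl 4,6-dioxobicyclo[3.2.1]oct-2-ene-1-carboxylate (C12 enone, C9=C11)
Conditions: 2-iodoxybenzoic acid (IBX), DMSO/toluene, 70 °C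
Reagents that add atoms: none
Why: IBX dehydrogenation of a ketone; the C12 ketone can enolise only toward C11 because C13 is a bridgehead, and the C16 ketone has no position that can be desaturated.

Step 9
Reactants: 11 methyl 4,6-dioxobicyclo[3.2.1]oct-2-ene-1-carboxylate
Product: 12 C16 ethylene ketal of 11 (dioxolane at C16, C12 enone retained)
Conditions: (Me3SiOCH2)2, Me3SiOTf (5 mol%), CH2Cl2, −78 to −20 °C
Reagents that add atoms: 1,2-bis(trimethylsilyloxy)ethane, C[Si](C)(C)OCCO[Si](C)(C)C
Why: Noyori ketalisation; the saturated cyclopentanone reacts much faster than the conjugated ketone.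

Step 10
Reactants: 12 C16 ethylene ketal of 11
Product: 13 endo allylic alcohol (C12 hydroxyl syn to the C15–C16 bridge, C9=C11)
Conditions: NaBH4, CeCl3·7H2O, MeOH, −78 °C
Reagents that add atoms: none
Why: Luche 1,2-reduction; hydride attacks C12 from the exo face, away from the two-carbon bridge and its dioxolane, so the hydroxyl comes out endo.

Step 11
Reactants: 13 endo allylic alcohol
Product: 14 exo 4-nitrobenzoate (C12 ester anti to the C15–C16 bridge)
Conditions: 4-O2NC6H4CO2H, PPh3, iPrO2CN=NCO2iPr, THF, 0 °C to rt
Reagents that add atoms: 4-nitrobenzoic acid, OC(=O)c1ccc(cc1)[N+](=O)[O-]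
Why: Mitsunobu inversion; the carboxylate displaces the oxyphosphonium from the open exo face. Attack at the neopentyl C9 and elimination toward the bridgehead are both blocked.

Step 12
Reactants: 14 exo 4-nitrobenzoate
Product: 15 exo allylic alcohol (C12 hydroxyl anti to the C15–C16 bridge, C9=C11, C8 methyl ester, C16 dioxolane)
Conditions: K2CO3 (0.2 equiv), MeOH, rt
Reagents that add atoms: none
Why: Transesterification of the activated aryl ester; the bridgehead methyl ester is too hindered to exchange.

Step 13
Reactants: 16 (tert-butyldimethylsilyloxy)acetaldehyde; 17 2-(triphenylphosphoranylidene)propanal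
Product: 18 (E)-4-(tert-butyldimethylsilyloxy)-2-methylbut-2-enal
Conditions: toluene, 80 °C
Reagents that add atoms: none
Why: Wittig reaction of a stabilised ylide, which gives the E enal; this geometry later places the C4 methyl cis to the C6 arm.

Step 14
Reactants: 18 (E)-4-(tert-butyldimethylsilyloxy)-2-methylbut-2-enal; 2 2-(triisopropylsilyloxy)buta-1,3-diene
Product: 19 ring A aldehyde (cyclohexene with C1 OTIPS enol ether toward C2, C4 methyl and formyl, C5 CH2OTBS cis to the methyl)
Conditions: (R)-3,3-diphenyl-1-(2-methylphenyl)tetrahydro-1H,3H-pyrrolo[1,2-c][1,3,2]oxazaborole·HN(SO2CF3)2 (20 mol%), CH2Cl2, −78 to −20 °C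
Reagents that add atoms: none
Why: Enantioselective Diels–Alder reaction with the same cationic oxazaborolidine; suprafacial addition to the E enal fixes C4 relative to C5, and the catalyst fixes the absolute sense. The para orientation gives the enol ether toward C2, as step 17 needs.

Step 15
Reactants: 19 ring A aldehyde
Product: 20 ring A alcohol (C19 hydroxymethyl on C4)
Conditions: NaBH4, MeOH, 0 °C
Reagents that add atoms: none
Why: Hydride reduction of the neopentyl aldehyde; both silyl groups are stable to borohydride.

Step 16
Reactants: 20 ring A alcohol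
Product: 21 ring A PMB ether (C19 OPMB, C1 OTIPS enol ether, C6 OTBS)
Conditions: NaH, 4-MeOC6H4CH2Cl, Bu4NI (cat.), THF/DMF, 0 °C to rt
Reagents that add atoms: 4-methoxybenzyl chloride, COc1ccc(CCl)cc1
Why: Williamson etherification; the C6 silyl ether is trans to the alkoxide and four carbons away, so silyl migration should not compete.

Step 17
Reactants: 21 ring A PMB ether
Product: 22 ring A enone (C1 ketone, C2=C3, C4 methyl and CH2OPMB, C5 CH2OTBS cis to the methyl)
Conditions: Pd(OAc)2 (1.1 equiv), DMSO/MeCN, 40 °C
Reagents that add atoms: none
Why: Saegusa–Ito oxidation; the enol ether from step 14 already points toward C2, so β-hydride loss from C3 gives the C2=C3 enone.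

Step 18
Reactants: 22 ring A enone
Product: 23 ring A enone dimethyl ketal
Conditions: MeOSiMe3, Me3SiOTf (5 mol%), CH2Cl2, −78 °C
Reagents that add atoms: methoxytrimethylsilane, CO[Si](C)(C)C
Why: Noyori ketalisation under aprotic conditions; the quaternary C4 prevents migration of the double bond.

Step 19
Reactants: 15 exo allylic alcohol; 23 ring A enone dimethyl ketal (3 equiv)
Product: 26 coupled enone methyl ester (C9–C10 bond on the face of ring C opposite the C15–C16 bridge, C11=C12, C1 enone, C16 dioxolane), via mixed ketal 24 (not isolated), via allyl dienyl ether 25 (not isolated)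
Conditions: EtCO2H (10 mol%), xylene, 140 °C, 4 Å sieves
Reagents that add atoms: none
Why: Ketal Claisen rearrangement; acid-catalysed exchange gives 24, loss of methanol can take only H10 (C2 is vinylic) and gives 25, and the [3,3] shift joins C10 to C9. The shift is suprafacial on the bicyclic allyl unit, so the exo C12–O bond becomes an exo C9–C10 bond and the alkene moves to C11=C12.

Step 20
Reactants: 26 coupled enone methyl ester
Product: 27 coupled enone carboxylic acid (C7 acid on C8)
Conditions: LiI, EtOAc, reflux; then dil. HCl
Reagents that add atoms: none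
Why: SN2 demethylation by iodide at the methyl carbon, which avoids attack at the hindered acyl carbon; enone, ketal and ethers are untouched.

Step 21
Reactants: 27 coupled enone carboxylic acid; 28 chloromethyl chlorosulfate
Product: 29 enone chloromethyl ester (key step precursor)
Conditions: NaHCO3, Bu4NHSO4 (10 mol%), CH2Cl2/H2O, rt
Reagents that add atoms: none
Why: Phase-transfer O-alkylation of the carboxylate; chlorosulfate is displaced in preference to chloride, so the chloromethyl ester is formed selectively.

Step 22
Reactants: 29 enone chloromethyl ester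
Product: 31 spiro-lactone enone (C10–C20 bond, δ-lactone C10–C20–O–C7–C8–C9, C20 anti to the C6 arm), via potassium dienolate 30 (not isolated)
Conditions: KN(SiMe3)2 (1.1 equiv), THF (0.005 M), −78 to 0 °C
Reagents that add atoms: none
Why: Proposed new method: an intramolecular C-alkylation of a ketone dienolate by a tethered acyloxymethyl chloride, for which the closest known reaction type is the intermolecular C-alkylation of ketone enolates with chloromethyl pivalate and related acyloxymethyl halides; the α-oxygen makes the CH2Cl carbon a fast SN2 acceptor. KN(SiMe3)2 can remove only H10, because C4 is quaternary and C2 is vinylic, so the cross-conjugated dienolate 30 forms and the C10 configuration of 29 is erased. C10 then displaces chloride from C20 in a 6-exo-tet closure that makes the δ-lactone and the spiro centre. The new centre is set by three elements that agree: allylic 1,3-strain with the enolate oxygen keeps H9 in the enolate plane, which puts C8 and its ester on one face and C11 on the other; the tether can reach only the face that C8 occupies; and that face is anti to the pseudoaxial C6 arm on C5. The step needs C- over O-alkylation (O-attack would require an eight-membered ring), ring closure over intermolecular alkylation (high dilution), and alkylation over attack of the enolate oxygen on the C7 carbonyl (shielded by the quaternary C8). The ester must reach its s-cis rotamer to close, which is the likely rate limit and the reason for warming to 0 °C.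

Step 23
Reactants: 31 spiro-lactone enone
Product: 32 saturated spiro-lactone ketone (C2–C3 and C11–C12 saturated)
Conditions: H2 (1 atm), 10% Pd/C, pyridine (0.5 equiv), EtOAc, rt
Reagents that add atoms: none
Why: Catalytic hydrogenation of the enone double bond and the ring C alkene in one operation; pyridine suppresses hydrogenolysis of the PMB ether. No stereocentre is formed.

Step 24
Reactants: 32 saturated spiro-lactone ketone
Product: 33 C1 alcohol (hydroxyl cis to C9, trans to C20)
Conditions: NaBH4, MeOH/THF, −20 °C
Reagents that add atoms: none
Why: Hydride reduction of the C1 ketone; hydride should arrive from the face of the C20 methylene, anti to both the bicyclic substituent on C10 and the C6 arm, which gives the alcohol cis to C9. The lactone is not reduced under these conditions.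

Step 25
Reactants: 33 C1 alcohol
Product: 34 diol ketone (C1 and C6 hydroxyls, C16 ketone)
Conditions: 1 M HCl, THF, rt
Reagents that add atoms: water, O
Why: Aqueous acid removes the primary TBS ether and the dioxolane in one operation; the PMB ether and the lactone are stable to dilute acid.

Step 26
Reactants: 34 diol ketone
Product: 35 diacetate ketone (C1 and C6 acetates, C16 ketone)
Conditions: Ac2O, pyridine, DMAP (cat.), CH2Cl2, rt
Reagents that add atoms: acetic anhydride, CC(=O)OC(C)=O
Why: DMAP-catalysed acetylation of the primary and the hindered secondary alcohol; placing it here keeps both acetates away from every later base or hydride.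

Step 27
Reactants: 35 diacetate ketone
Product: 36 exocyclic alkene diacetate (C16=C17)
Conditions: Zn, CH2Br2, TiCl4, THF/CH2Cl2, 0 °C to rt
Reagents that add atoms: dibromomethane, BrCBr
Why: Takai–Lombardo methylenation, which converts ketones and leaves acetates and the lactone alone because the reagent is not basic.

Step 28
Reactants: 36 exocyclic alkene diacetate
Product: 37 C15 allylic alcohol (hydroxyl anti to the C9–C11–C12 bridge)
Conditions: SeO2 (0.5 equiv), tBuOOH, CH2Cl2, rt
Reagents that add atoms: selenium dioxide, O=[Se]=O; tert-butyl hydroperoxide, CC(C)(C)OO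
Why: Allylic oxidation by ene reaction and [2,3] shift; C15 carries the only allylic hydrogens that are not at a bridgehead. Oxygen is expected on the open face, and the centre is removed in step 29.

Step 29
Reactants: 37 C15 allylic alcohol
Product: 38 enone PMB ether (C15 ketone, C16=C17)
Conditions: Dess–Martin periodinane, NaHCO3, CH2Cl2, 0 °C
Reagents that add atoms: none
Why: Buffered Dess–Martin oxidation of the allylic alcohol, mild enough for the α-methylene ketone it creates.

Step 30
Reactants: 38 enone PMB ether
Product: 39 CNP0370815.4 (target)
Conditions: DDQ, CH2Cl2/pH 7 buffer 10:1, 0 °C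
Reagents that add atoms: none
Why: Oxidative cleavage of the PMB ether under neutral conditions, so the C6 acetate cannot migrate to the freed C19 hydroxyl and the enone meets no nucleophile.

## Compound list

1 | but-3-en-2-one | CC(=O)C=C | starting material
2 | 2-(triisopropylsilyloxy)buta-1,3-diene | C=CC(=C)O[Si](C(C)C)(C(C)C)C(C)C | intermediate
3 | pent-4-ynal | C#CCCC=O | starting material
4 | 2-methylidenepent-4-ynal | C=C(CC#C)C=O | intermediate
5 | (R)-1-(prop-2-ynyl)-4-(triisopropylsilyloxy)cyclohex-3-ene-1-carbaldehyde | C#CC[C@]1(C=O)CC=C(O[Si](C(C)C)(C(C)C)C(C)C)CC1 | intermediate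
6 | 6-methylidene-4-oxobicyclo[3.2.1]octane-1-carbaldehyde | C=C1C[C@]2(C=O)C[C@H]1C(=O)CC2 | intermediate
7 | 6-methylidene-4-oxobicyclo[3.2.1]octane-1-carboxylic acid | C=C1C[C@]2(C(=O)O)C[C@H]1C(=O)CC2 | intermediate
8 | methyl 6-methylidene-4-oxobicyclo[3.2.1]octane-1-carboxylate | C=C1C[C@]2(C(=O)OC)C[C@H]1C(=O)CC2 | intermediate
9 | secondary ozonide of 8 (spiro-1,2,4-trioxolane at C16, both C16 epimers) | C1OOC2(O1)C[C@]3(C(=O)OC)C[C@H]2C(=O)CC3 | intermediate (not isolated)
10 | methyl 4,6-dioxobicyclo[3.2.1]octane-1-carboxylate | O=C1C[C@]2(C(=O)OC)C[C@H]1C(=O)CC2 | intermediate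
11 | methyl 4,6-dioxobicyclo[3.2.1]oct-2-ene-1-carboxylate | O=C1C[C@]2(C(=O)OC)C[C@H]1C(=O)C=C2 | intermediate
12 | C16 ethylene ketal of 11 | O1CCOC15C[C@]2(C(=O)OC)C[C@H]5C(=O)C=C2 | intermediate
13 | endo allylic alcohol (C12 hydroxyl syn to the C15–C16 bridge) | O1CCOC15C[C@]2(C(=O)OC)C[C@H]5[C@H](O)C=C2 | intermediate
14 | exo 4-nitrobenzoate (C12 ester anti to the C15–C16 bridge) | O1CCOC15C[C@]2(C(=O)OC)C[C@H]5[C@@H](OC(=O)c3ccc(cc3)[N+](=O)[O-])C=C2 | intermediate
15 | exo allylic alcohol (C12 hydroxyl anti to the C15–C16 bridge) | O1CCOC15C[C@]2(C(=O)OC)C[C@H]5[C@@H](O)C=C2 | intermediate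
16 | (tert-butyldimethylsilyloxy)acetaldehyde | O=CCO[Si](C)(C)C(C)(C)C | starting material
17 | 2-(triphenylphosphoranylidene)propanal | CC(C=O)=P(c1ccccc1)(c1ccccc1)c1ccccc1 | starting material
18 | (E)-4-(tert-butyldimethylsilyloxy)-2-methylbut-2-enal | O=C/C(C)=C/CO[Si](C)(C)C(C)(C)C | intermediate
19 | ring A aldehyde (1-methyl-6-(TBS-oxymethyl)-4-(TIPS-oxy)cyclohex-3-ene-1-carbaldehyde, methyl cis to the silyloxymethyl arm) | CC(C)[Si](OC1=CC[C@](C)(C=O)[C@@H](CO[Si](C)(C)C(C)(C)C)C1)(C(C)C)C(C)C | intermediate
20 | ring A alcohol (C19 hydroxymethyl) | CC(C)[Si](OC1=CC[C@](C)(CO)[C@@H](CO[Si](C)(C)C(C)(C)C)C1)(C(C)C)C(C)C | intermediate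
21 | ring A PMB ether | CC(C)[Si](OC1=CC[C@](C)(COCc2ccc(OC)cc2)[C@@H](CO[Si](C)(C)C(C)(C)C)C1)(C(C)C)C(C)C | intermediate
22 | ring A enone (4-methyl-4-(PMB-oxymethyl)-5-(TBS-oxymethyl)cyclohex-2-en-1-one, methyl cis to the C5 arm) | O=C1C=C[C@](C)(COCc2ccc(OC)cc2)[C@@H](CO[Si](C)(C)C(C)(C)C)C1 | intermediate
23 | ring A enone dimethyl ketal | COC1(OC)C=C[C@](C)(COCc2ccc(OC)cc2)[C@@H](CO[Si](C)(C)C(C)(C)C)C1 | intermediate
24 | mixed methyl allyl ketal (C12–O–C1, both C1 epimers) | O1CCOC15C[C@]2(C(=O)OC)C[C@H]5[C@@H](OC6(OC)C=C[C@](C)(COCc7ccc(OC)cc7)[C@@H](CO[Si](C)(C)C(C)(C)C)C6)C=C2 | intermediate (not isolated)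
25 | allyl dienyl ether (C12–O–C1=C10, C2=C3) | O1CCOC15C[C@]2(C(=O)OC)C[C@H]5[C@@H](OC6=C[C@H](CO[Si](C)(C)C(C)(C)C)[C@@](C)(COCc7ccc(OC)cc7)C=C6)C=C2 | intermediate (not isolated)
26 | coupled enone methyl ester (C9–C10 exo, C11=C12, C16 dioxolane) | O1CCOC15C[C@]2(C(=O)OC)C[C@H]5C=C[C@H]2[C@@H]1C(=O)C=C[C@](C)(COCc3ccc(OC)cc3)[C@H]1CO[Si](C)(C)C(C)(C)C | intermediate
27 | coupled enone carboxylic acid | O1CCOC15C[C@]2(C(=O)O)C[C@H]5C=C[C@H]2[C@@H]1C(=O)C=C[C@](C)(COCc3ccc(OC)cc3)[C@H]1CO[Si](C)(C)C(C)(C)C | intermediate
28 | chloromethyl chlorosulfate | ClCOS(=O)(=O)Cl | starting material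
29 | enone chloromethyl ester (key step precursor) | O1CCOC15C[C@]2(C(=O)OCCl)C[C@H]5C=C[C@H]2[C@@H]1C(=O)C=C[C@](C)(COCc3ccc(OC)cc3)[C@H]1CO[Si](C)(C)C(C)(C)C | intermediate
30 | potassium dienolate of 29 (C10=C1–O−, C2=C3) | O1CCOC15C[C@]2(C(=O)OCCl)C[C@H]5C=C[C@H]2C1=C([O-])C=C[C@](C)(COCc3ccc(OC)cc3)[C@H]1CO[Si](C)(C)C(C)(C)C.[K+] | intermediate (not isolated)
31 | spiro-lactone enone (key step product) | O1CCOC15C[C@]23C[C@H]5C=C[C@H]2[C@@]1(COC3=O)C(=O)C=C[C@](C)(COCc4ccc(OC)cc4)[C@H]1CO[Si](C)(C)C(C)(C)C | intermediate
32 | saturated spiro-lactone ketone | O1CCOC15C[C@]23C[C@H]5CC[C@H]2[C@@]1(COC3=O)C(=O)CC[C@](C)(COCc4ccc(OC)cc4)[C@H]1CO[Si](C)(C)C(C)(C)C | intermediate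
33 | C1 alcohol (hydroxyl cis to C9) | O1CCOC15C[C@]23C[C@H]5CC[C@H]2[C@@]1(COC3=O)[C@@H](O)CC[C@](C)(COCc4ccc(OC)cc4)[C@H]1CO[Si](C)(C)C(C)(C)C | intermediate
34 | diol ketone (C1 and C6 hydroxyls, C16 ketone) | O=C1C[C@]23C[C@H]1CC[C@H]2[C@@]1(COC3=O)[C@@H](O)CC[C@](C)(COCc4ccc(OC)cc4)[C@H]1CO | intermediate
35 | diacetate ketone | O=C1C[C@]23C[C@H]1CC[C@H]2[C@@]1(COC3=O)[C@@H](OC(C)=O)CC[C@](C)(COCc4ccc(OC)cc4)[C@H]1COC(C)=O | intermediate
36 | exocyclic alkene diacetate | C=C1C[C@]23C[C@H]1CC[C@H]2[C@@]1(COC3=O)[C@@H](OC(C)=O)CC[C@](C)(COCc4ccc(OC)cc4)[C@H]1COC(C)=O | intermediate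
37 | C15 allylic alcohol (hydroxyl anti to the C9–C11–C12 bridge) | C=C1[C@H](O)[C@]23C[C@H]1CC[C@H]2[C@@]1(COC3=O)[C@@H](OC(C)=O)CC[C@](C)(COCc4ccc(OC)cc4)[C@H]1COC(C)=O | intermediate
38 | enone PMB ether | C=C1C(=O)[C@]23C[C@H]1CC[C@H]2[C@@]1(COC3=O)[C@@H](OC(C)=O)CC[C@](C)(COCc4ccc(OC)cc4)[C@H]1COC(C)=O | intermediate
39 | CNP0370815.4 | C=C1C(=O)[C@]23C[C@H]1CC[C@H]2[C@@]1(COC3=O)[C@@H](OC(C)=O)CC[C@](C)(CO)[C@H]1COC(C)=O | target

## Step count and least certain steps

Total: 30 steps. Longest linear sequence: 23 steps (steps 2–12 from pent-4-ynal, then steps 19–30).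

**Step 22 (key step, proposed new method).**
- What may go wrong: the enolate oxygen may attack the activated C7 acyl carbon with loss of chloromethoxide, intermolecular alkylation may overtake a slow closure because the ester prefers its s-trans rotamer, and the facial preference fails if the C9–C10 rotamer with H9 in the enolate plane is not the reacting one.
- Fallback, from 27 back to 31, using known chemistry: double deprotonation of acid 27 with KN(SiMe3)2 and aldol addition of the C10 enolate to monomeric formaldehyde would give the hydroxymethyl keto acid F1. The face is then chosen by the C6 arm alone. Lactonisation with 2,4,6-trichlorobenzoyl chloride, Et3N and DMAP would return the route at 31.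

**Step 19 (ketal Claisen rearrangement).**
- What may go wrong: the hindered axial alcohol may exchange only slowly into the mixed ketal, and the allylic C12–O bond may ionise under acid at 140 °C, so that elimination or scrambling competes with the [3,3] shift.
- Fallback, from 22 and 12 back to 26: enone 22 would be converted with LiN(iPr)2 and Me3SiCl into the ring A silyl dienol ether F2. Its Mukaiyama–Michael addition to enone 12 (Me3SiOTf cat.) should occur at C9 from the exo face and give the C12 silyl enol ether F3. CsF and PhNTf2 would turn F3 into the C12 enol triflate F4. Reduction with Pd(OAc)2, PPh3, HCO2H and Bu3N would give the C11=C12 alkene and return the route at 26. This path needs neither 13–15 nor 23.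

**Step 14 (cycloaddition of the trisubstituted enal).**
- What may go wrong: the β-substituted, α-methyl enal may add too slowly at low temperature, and enantioselectivity may erode if the uncatalysed pathway or binding at the silyl ether oxygen competes.
- Fallback, from 18 back to 22: the more reactive 1-(dimethylamino)-3-(tert-butyldimethylsilyloxy)buta-1,3-diene would be used with a trivalent chromium salen catalyst, [Cr(salen)]SbF6 with salen = N,N′-bis(3,5-di-tert-butylsalicylidene)cyclohexane-1,2-diamine dianion, in the enantiomeric form that exposes the required face. This would give the aminocyclohexene aldehyde F5. LiAlH4 would reduce it to the amino alcohol F6. Cold dilute HCl would hydrolyse the enol ether and eliminate dimethylamine to give the hydroxymethyl enone F7. 4-Methoxybenzyl trichloroacetimidate with catalytic acid would return the route at 22.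

**Step 23 (hydrogenation).**
- What may go wrong: the C11=C12 bond is flanked by the axial spiro centre on one face and the bridge with its dioxolane on the other, so uptake may be slow and hydrogenolysis of the PMB ether may catch up.
- Fallback, from 31 back to 32: conjugate reduction of the enone with [(Ph3P)CuH]6 would give the ring A saturated ketone F8, which still holds C11=C12. Diimide, generated from 2-nitrobenzenesulfonohydrazide and Et3N, would then reduce the ring C alkene without touching the benzyl ether and return the route at 32.

**Step 24 (C1 reduction).**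
- What may go wrong: facial selectivity may be poor, because the face anti to C9 and the C6 arm is also the face of the axial C20 methylene if ring A adopts the other chair.
- Fallback, from 32 back to 33, making no new compound (F0): reagent control in place of substrate control, with (R)-1-methyl-3,3-diphenyltetrahydro-1H,3H-pyrrolo[1,2-c][1,3,2]oxazaborole and catecholborane. The quaternary C10 acts as the large group and the C2 methylene as the small group.

## Further compounds

F1 | step 22 | hydroxymethyl keto acid (C20 hydroxymethyl on C10, C7 acid) | O1CCOC15C[C@]2(C(=O)O)C[C@H]5C=C[C@H]2[C@@]1(CO)C(=O)C=C[C@](C)(COCc3ccc(OC)cc3)[C@H]1CO[Si](C)(C)C(C)(C)C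
F2 | step 19 | ring A trimethylsilyl dienol ether of 22 | C[Si](C)(C)OC1=C[C@H](CO[Si](C)(C)C(C)(C)C)[C@@](C)(COCc2ccc(OC)cc2)C=C1
F3 | step 19 | Michael adduct as C12 trimethylsilyl enol ether | O1CCOC15C[C@]2(C(=O)OC)C[C@H]5C(O[Si](C)(C)C)=C[C@H]2[C@@H]1C(=O)C=C[C@](C)(COCc3ccc(OC)cc3)[C@H]1CO[Si](C)(C)C(C)(C)C
F4 | step 19 | C12 enol triflate | O1CCOC15C[C@]2(C(=O)OC)C[C@H]5C(OS(=O)(=O)C(F)(F)F)=C[C@H]2[C@@H]1C(=O)C=C[C@](C)(COCc3ccc(OC)cc3)[C@H]1CO[Si](C)(C)C(C)(C)C
F5 | step 14 | aminocyclohexene aldehyde (cycloadduct of 18 with the aminosilyloxydiene) | CN(C)C1C=C(O[Si](C)(C)C(C)(C)C)C[C@H](CO[Si](C)(C)C(C)(C)C)[C@@]1(C)C=O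
F6 | step 14 | amino alcohol | CN(C)C1C=C(O[Si](C)(C)C(C)(C)C)C[C@H](CO[Si](C)(C)C(C)(C)C)[C@@]1(C)CO
F7 | step 14 | hydroxymethyl enone | O=C1C=C[C@](C)(CO)[C@@H](CO[Si](C)(C)C(C)(C)C)C1
F8 | step 23 | ring A saturated spiro-lactone ketone with C11=C12 | O1CCOC15C[C@]23C[C@H]5C=C[C@H]2[C@@]1(COC3=O)C(=O)CC[C@](C)(COCc4ccc(OC)cc4)[C@H]1CO[Si](C)(C)C(C)(C)C
F0 | step 24 | none | none
A1 | alternative 1 | bicyclo[3.2.1]octenone β-keto ester | CC(C)(C)OC(=O)[C@@H]1C(=O)[C@]23C[C@H]1C=C[C@H]2[C@@]1(COC3=O)[C@@H](OC(C)=O)CC[C@](C)(CO[Si](c4ccccc4)(c5ccccc5)C(C)(C)C)[C@H]1COC(C)=O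
A2 | alternative 2 | cis-fused tricyclic silyl enol ether | C[Si](C)(C)OC1=C2CC=CC[C@H]2[C@@]3(CO[Si](C)(C)C(C)(C)C)C(OC)=CC[C@](C)(C(=O)OC)[C@H]3C1(OC)OC
A3 | alternative 3 | tetracyclic siloxane cycloadduct | CC(=O)[C@]23CC=C[C@H]4[C@H]2[C@@]1(COC3=O)[C@@H](O[Si](C)(C)C(C)(C)C)CC[C@](C)(COCc5ccc(OC)cc5)[C@H]1CO[Si]4(C)C
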